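The pyran ring is disconnected across C2–C3 and O1–C8a (chromene numbering), which removes acetone and leaves an aryl methyl ketone that carries fluoride at C8a. The key step exploits two features of the benzene ring: C8a lies ortho to the C4 carbonyl carbon and para to the ester-bearing C6, so its fluoride is doubly activated, and C3 is the enolisable α-carbon of that ketone. In one operation the lithium enolate adds to acetone (C3–C2) and the resulting tertiary alkoxide displaces fluoride (O1–C8a), giving the 2,2-dimethylchroman-4-one. The hexasubstituted fluoroarene is assembled from methyl 4-fluoro-2-methylbenzoate; reduction and acid-mediated dehydration with global deprotection then deliver the chromene.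

Key step: step 7

Assumption: silyl ether 9 is taken as a catalogue reagent; the target has no stereocentre, so no stereocontrol is needed.

Step 1
Reactants: 1 methyl 4-fluoro-2-methylbenzoate
Product: 3 methyl 4-fluoro-2-hydroxy-6-methylbenzoate, via aryl trifluoroacetate 2 (not isolated)
Conditions: [RuCl2(p-cymene)]2 (2.5 mol %), K2S2O8, CF3CO2H/(CF3CO)2O, 80 °C; aqueous work-up
Reagents that add atoms: trifluoroacetic acid, OC(=O)C(F)(F)F
Why: Ester-directed ortho C–H hydroxylation catalysed by divalent ruthenium (cyclometalation, persulfate oxidation, C–O reductive elimination to the aryl trifluoroacetate, hydrolysis on work-up) should occur at C6, the only C–H ortho to the ester.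

Step 2
Reactants: 3 methyl 4-fluoro-2-hydroxy-6-methylbenzoate
Product: 4 methyl 3-bromo-4-fluoro-6-hydroxy-2-methylbenzoate
Conditions: NBS, MeCN, 0 °C → rt
Reagents that add atoms: N-bromosuccinimide, O=C1CCC(=O)N1Br
Why: Electrophilic aromatic bromination of a salicylate should go para to the hydroxyl (C3, also ortho to F and CH3), and any ortho isomer would be removed by chromatography.

Step 3
Reactants: 4 methyl 3-bromo-4-fluoro-6-hydroxy-2-methylbenzoate
Product: 5 methyl 3-bromo-4-fluoro-6-(methoxymethoxy)-2-methylbenzoate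
Conditions: NaH, MOMCl, DMF, 0 °C → rt
Reagents that add atoms: chloromethyl methyl ether, COCCl
Why: Williamson-type O-alkylation of the sodium phenoxide gives the MOM ether, which later directs metalation and keeps a deactivating phenoxide out of the key step.

Step 4
Reactants: 5 methyl 3-bromo-4-fluoro-6-(methoxymethoxy)-2-methylbenzoate; 6 1-bromo-3-methylbut-2-ene (prenyl bromide)
Product: 8 methyl 3-bromo-4-fluoro-6-(methoxymethoxy)-2-methyl-5-(3-methylbut-2-en-1-yl)benzoate, via arylmagnesium chloride 7 (not isolated)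
Conditions: TMPMgCl·LiCl, THF, −20 °C; then CuBr·SMe2 (10 mol %), 6, −20 → 0 °C
Reagents that add atoms: none
Why: Directed ortho-magnesiation should take the only ring C–H (flanked by OMOM and F) while the ester and aryl bromide survive the amide base, and copper-catalysed allylic substitution (SN2) should then occur at the unhindered CH2 terminus because attack at the tertiary terminus would build a quaternary benzylic carbon.

Step 5
Reactants: 8 methyl 3-bromo-4-fluoro-6-(methoxymethoxy)-2-methyl-5-(3-methylbut-2-en-1-yl)benzoate; 9 [4-(bromomethyl)phenoxy](tert-butyl)dimethylsilane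
Product: 11 methyl 3-bromo-2-[2-(4-{[tert-butyl(dimethyl)silyl]oxy}phenyl)ethyl]-4-fluoro-6-(methoxymethoxy)-5-(3-methylbut-2-en-1-yl)benzoate, via benzylic organolithium 10 (not isolated)
Conditions: LiN(iPr)2, THF, −78 °C; then 9, −78 → −20 °C
Reagents that add atoms: none
Why: Lateral lithiation of the ortho-toluate (the CH3 anion is conjugated to the ester, and the amide base does not exchange the aryl bromide) followed by SN2 benzylation should build the arylethyl chain.

Step 6
Reactants: 11 methyl 3-bromo-2-[2-(4-{[tert-butyl(dimethyl)silyl]oxy}phenyl)ethyl]-4-fluoro-6-(methoxymethoxy)-5-(3-methylbut-2-en-1-yl)benzoate; 12 tributyl(1-ethoxyethenyl)stannane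
Product: 14 methyl 3-acetyl-2-[2-(4-{[tert-butyl(dimethyl)silyl]oxy}phenyl)ethyl]-4-fluoro-6-(methoxymethoxy)-5-(3-methylbut-2-en-1-yl)benzoate, via enol ether 13 (not isolated)
Conditions: Pd(PPh3)2Cl2 (5 mol %), toluene, 100 °C; then 1 M HCl (aq), THF, rt
Reagents that add atoms: water, O
Why: Stille coupling of the aryl bromide with the acetyl-anion equivalent and brief acid hydrolysis of the enol ether should give the methyl ketone while the MOM and silyl ethers survive.

Step 7
Reactants: 14 methyl 3-acetyl-2-[2-(4-{[tert-butyl(dimethyl)silyl]oxy}phenyl)ethyl]-4-fluoro-6-(methoxymethoxy)-5-(3-methylbut-2-en-1-yl)benzoate; 15 acetone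
Product: 18 methyl 5-[2-(4-{[tert-butyl(dimethyl)silyl]oxy}phenyl)ethyl]-7-(methoxymethoxy)-2,2-dimethyl-8-(3-methylbut-2-en-1-yl)-4-oxo-3,4-dihydro-2H-chromene-6-carboxylate, via lithium enolate 16 (not isolated), via lithium aldolate 17 (not isolated)
Conditions: LiN(iPr)2, THF, −78 °C; 15, −78 °C; then DMPU, −78 °C → rt
Reagents that add atoms: none
Why: Kinetic deprotonation of the methyl ketone gives enolate 16, whose carbon (the future C3) adds to the carbonyl carbon of acetone (C2) to give tertiary aldolate 17, and its oxygen then attacks C8a through a Meisenheimer adduct that expels fluoride. The closest known reaction type is the tandem aldol addition/intramolecular SNAr of 2-fluoroaryl ketones, the fluoride counterpart of the Kabbe chromanone synthesis, here a formal [4+2] annulation of acetone. The pyranone ring closes by 6-exo-trig attack of the alkoxide on the arene carbon followed by loss of fluoride (addition–elimination). No stereocentre is created because C2 carries two methyl groups. The step needs enolisation at the acetyl CH3 in preference to the benzylic CH2, which the far higher acidity of the ketone under kinetic conditions secures. It also needs ring closure to outrun retro-aldol and E1cB dehydration, which the irreversible SNAr on a doubly activated fluoride, the DMPU-loosened alkoxide and the MOM ether (no deactivating phenoxide) should secure.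

Step 8
Reactants: 18 methyl 5-[2-(4-{[tert-butyl(dimethyl)silyl]oxy}phenyl)ethyl]-7-(methoxymethoxy)-2,2-dimethyl-8-(3-methylbut-2-en-1-yl)-4-oxo-3,4-dihydro-2H-chromene-6-carboxylate
Product: 20 methyl 7-hydroxy-5-[2-(4-hydroxyphenyl)ethyl]-2,2-dimethyl-8-(3-methylbut-2-en-1-yl)-2H-chromene-6-carboxylate, via chromanol 19 (not isolated)
Conditions: NaBH4, THF/H2O, 0 °C → rt; then 3 M HCl (aq), 50 °C
Reagents that add atoms: none
Why: Chemoselective borohydride reduction of the ketone (the hindered ester is untouched) gives racemic chromanol 19, whose benzylic cation, stabilised by the ortho and para oxygens, should lose a proton (E1 dehydration) to the conjugated chromene while the same acid hydrolyses the MOM acetal and the aryl silyl ether; the transient C4 stereocentre is destroyed.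

Compound list
1 | methyl 4-fluoro-2-methylbenzoate | COC(=O)c1ccc(F)cc1C | starting material
2 | methyl 4-fluoro-2-methyl-6-(trifluoroacetoxy)benzoate | COC(=O)c1c(OC(=O)C(F)(F)F)cc(F)cc1C | intermediate
3 | methyl 4-fluoro-2-hydroxy-6-methylbenzoate | COC(=O)c1c(O)cc(F)cc1C | intermediate
4 | methyl 3-bromo-4-fluoro-6-hydroxy-2-methylbenzoate | COC(=O)c1c(O)cc(F)c(Br)c1C | intermediate
5 | methyl 3-bromo-4-fluoro-6-(methoxymethoxy)-2-methylbenzoate | COC(=O)c1c(OCOC)cc(F)c(Br)c1C | intermediate
6 | 1-bromo-3-methylbut-2-ene (prenyl bromide) | CC(C)=CCBr | starting material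
7 | arylmagnesium chloride from 5, magnesiated at C5 | COC(=O)c1c(OCOC)c([Mg]Cl)c(F)c(Br)c1C | intermediate
8 | methyl 3-bromo-4-fluoro-6-(methoxymethoxy)-2-methyl-5-(3-methylbut-2-en-1-yl)benzoate | COC(=O)c1c(OCOC)c(CC=C(C)C)c(F)c(Br)c1C | intermediate
9 | [4-(bromomethyl)phenoxy](tert-butyl)dimethylsilane | CC(C)(C)[Si](C)(C)Oc1ccc(CBr)cc1 | starting material
10 | benzylic organolithium from 8, lithiated at the C2 methyl | COC(=O)c1c(OCOC)c(CC=C(C)C)c(F)c(Br)c1C[Li] | intermediate
11 | methyl 3-bromo-2-[2-(4-{[tert-butyl(dimethyl)silyl]oxy}phenyl)ethyl]-4-fluoro-6-(methoxymethoxy)-5-(3-methylbut-2-en-1-yl)benzoate | COC(=O)c1c(OCOC)c(CC=C(C)C)c(F)c(Br)c1CCc1ccc(O[Si](C)(C)C(C)(C)C)cc1 | intermediate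
12 | tributyl(1-ethoxyethenyl)stannane | CCCC[Sn](CCCC)(CCCC)C(=C)OCC | starting material
13 | methyl 2-[2-(4-{[tert-butyl(dimethyl)silyl]oxy}phenyl)ethyl]-3-(1-ethoxyethenyl)-4-fluoro-6-(methoxymethoxy)-5-(3-methylbut-2-en-1-yl)benzoate | COC(=O)c1c(OCOC)c(CC=C(C)C)c(F)c(C(=C)OCC)c1CCc1ccc(O[Si](C)(C)C(C)(C)C)cc1 | intermediate
14 | methyl 3-acetyl-2-[2-(4-{[tert-butyl(dimethyl)silyl]oxy}phenyl)ethyl]-4-fluoro-6-(methoxymethoxy)-5-(3-methylbut-2-en-1-yl)benzoate | COC(=O)c1c(OCOC)c(CC=C(C)C)c(F)c(C(C)=O)c1CCc1ccc(O[Si](C)(C)C(C)(C)C)cc1 | intermediate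
15 | acetone (propan-2-one) | CC(C)=O | starting material
16 | lithium enolate of 14 | COC(=O)c1c(OCOC)c(CC=C(C)C)c(F)c(C(=C)O[Li])c1CCc1ccc(O[Si](C)(C)C(C)(C)C)cc1 | intermediate
17 | lithium aldolate (lithium alkoxide of the 3-hydroxy-3-methylbutanoyl arene) | COC(=O)c1c(OCOC)c(CC=C(C)C)c(F)c(C(=O)CC(C)(C)O[Li])c1CCc1ccc(O[Si](C)(C)C(C)(C)C)cc1 | intermediate
18 | methyl 5-[2-(4-{[tert-butyl(dimethyl)silyl]oxy}phenyl)ethyl]-7-(methoxymethoxy)-2,2-dimethyl-8-(3-methylbut-2-en-1-yl)-4-oxo-3,4-dihydro-2H-chromene-6-carboxylate | COC(=O)c1c(OCOC)c(CC=C(C)C)c2OC(C)(C)CC(=O)c2c1CCc1ccc(O[Si](C)(C)C(C)(C)C)cc1 | intermediate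
19 | methyl 5-[2-(4-{[tert-butyl(dimethyl)silyl]oxy}phenyl)ethyl]-4-hydroxy-7-(methoxymethoxy)-2,2-dimethyl-8-(3-methylbut-2-en-1-yl)-3,4-dihydro-2H-chromene-6-carboxylate (racemic) | COC(=O)c1c(OCOC)c(CC=C(C)C)c2OC(C)(C)CC(O)c2c1CCc1ccc(O[Si](C)(C)C(C)(C)C)cc1 | intermediate
20 | methyl 7-hydroxy-5-[2-(4-hydroxyphenyl)ethyl]-2,2-dimethyl-8-(3-methylbut-2-en-1-yl)-2H-chromene-6-carboxylate | COC(=O)c1c(O)c(CC=C(C)C)c2c(c1CCc1ccc(O)cc1)C=CC(C)(C)O2 | target

Total step count: 8. Longest linear sequence: 8 steps (1 → 20).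

Steps most likely to fail

Step 7. The aldolate may revert by retro-aldol or lose water by E1cB elimination faster than it closes onto C8a, and the alkoxide may strip the silyl ether. The fallback sets out from 14 and returns at 18. The fluoride of 14 would be exchanged for hydroxyl with 2-(methylsulfonyl)ethanol and NaH in DMF (SNAr by the alkoxide, then loss of methyl vinyl sulfone) to give the ortho-hydroxyaryl methyl ketone F1. F1 would then be condensed with acetone and pyrrolidine in MeOH at 50 °C (Kabbe chromanone synthesis: enamine aldol condensation to the β,β-dimethyl enone, then oxa-Michael closure by the phenol) to give 18.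

Step 4. Magnesiation may stray to the benzylic CH3, the ortho-fluoro arylmagnesium 7 may lose MgClF to an aryne on warming, and the allylic substitution may go at the tertiary terminus. The fallback sets out from 4 and returns at 8. Phenol 4 would be O-alkylated with tert-butyl 2-methylbut-3-en-2-yl carbonate and Pd(PPh3)4 in THF at 0 °C (Tsuji–Trost etherification at the tertiary terminus) to give the 1,1-dimethylallyl aryl ether F2. Aromatic Claisen rearrangement in toluene at 110 °C would move the allyl unit, with allylic inversion, to the only free ortho carbon and give the ortho-prenyl phenol F3. NaH and MOMCl in DMF would then give 8.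

Step 8. Under hot aqueous acid the liberated C7 phenol may add across the prenyl double bond, the benzylic cation may be trapped or oligomerise, and elimination may stall. The fallback sets out from 18 and returns at 20. Ketone 18 would be converted with KN(SiMe3)2 and PhNTf2 (THF, −78 °C) into the enol triflate F4. F4 would be reduced with Pd(OAc)2, PPh3, Bu3N and HCO2H in DMF at 60 °C (palladium-catalysed formate reduction of a vinyl triflate) to the protected chromene F5. 2 M HCl (aq) in THF at room temperature would then remove the MOM and silyl groups, with no carbocation at C4, to give 20.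

Further compounds
F1 | step 7 | methyl 3-acetyl-2-[2-(4-{[tert-butyl(dimethyl)silyl]oxy}phenyl)ethyl]-4-hydroxy-6-(methoxymethoxy)-5-(3-methylbut-2-en-1-yl)benzoate | COC(=O)c1c(OCOC)c(CC=C(C)C)c(O)c(C(C)=O)c1CCc1ccc(O[Si](C)(C)C(C)(C)C)cc1
F2 | step 4 | methyl 3-bromo-4-fluoro-2-methyl-6-[(2-methylbut-3-en-2-yl)oxy]benzoate | COC(=O)c1c(OC(C)(C)C=C)cc(F)c(Br)c1C
F3 | step 4 | methyl 3-bromo-4-fluoro-6-hydroxy-2-methyl-5-(3-methylbut-2-en-1-yl)benzoate | COC(=O)c1c(O)c(CC=C(C)C)c(F)c(Br)c1C
F4 | step 8 | methyl 5-[2-(4-{[tert-butyl(dimethyl)silyl]oxy}phenyl)ethyl]-7-(methoxymethoxy)-2,2-dimethyl-8-(3-methylbut-2-en-1-yl)-4-{[(trifluoromethyl)sulfonyl]oxy}-2H-chromene-6-carboxylate | COC(=O)c1c(OCOC)c(CC=C(C)C)c2OC(C)(C)C=C(OS(=O)(=O)C(F)(F)F)c2c1CCc1ccc(O[Si](C)(C)C(C)(C)C)cc1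
F5 | step 8 | methyl 5-[2-(4-{[tert-butyl(dimethyl)silyl]oxy}phenyl)ethyl]-7-(methoxymethoxy)-2,2-dimethyl-8-(3-methylbut-2-en-1-yl)-2H-chromene-6-carboxylate | COC(=O)c1c(OCOC)c(CC=C(C)C)c2OC(C)(C)C=Cc2c1CCc1ccc(O[Si](C)(C)C(C)(C)C)cc1
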